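# Proposal: synthesis of CNP0545483.1 by a prenyltransferase-triggered closure of the eight-membered ring

## The problem

The target is an 8-oxabicyclo[5.2.1]decane-6,9,10-trione: an eight-membered carbocycle (numbered C1–C8 here) bridged by a γ-lactone, whose carbonyl C9 sits on C5 and whose oxygen sits on C3, with the ketone C4 as the one-atom bridge. C1 carries H and isobutyryl, C2 is a ketone, C3 and C5 each carry a prenyl group, C6 is CH2, C7 carries H and prenyl, and C8 carries methyl and the (E)-4-hydroperoxy-4-methylpent-2-enyl chain. The configuration is 1R,3S,5R,7S,8R. C3 and C5 are quaternary bridgeheads that must be cis and can only be set before the carbocycle exists. C7 and C8 are a vicinal tertiary/quaternary pair, and C1 is an epimerisable β-diketone methine that can be left to equilibrate. At each bridgehead the two carbon substituents are sterically similar, so relative control between C3 and C5 is the hidden difficulty. The tertiary allylic hydroperoxide will not survive phosphines, low-valent metals, strong base or enolate chemistry, the three prenyl groups will not survive strong acid or free electrophiles, and the tricarbonyl array around C3 is open to retro-Claisen cleavage. The enabling feature is that C7 and C8 are the two ends of a former E-trisubstituted alkene on the C5 arm, while C1 is the nucleophilic carbon of a β-diketone on the C3 arm. With both arms on the same face of a furan-2,4-dione, adding a prenyl cation at C7 and C1 at C8 completes the carbocycle.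

## Retrosynthesis

**22 to 21.** The O–O unit is put on last, by exchanging the tertiary allylic hydroxyl of 21 for OOH. Every earlier stage uses phosphines, palladium, copper, amines or an enzyme in buffer, none of which a hydroperoxide tolerates. A late singlet-oxygen ene reaction would not distinguish four trisubstituted alkenes. The forward reaction must ionise only the doubly stabilised tertiary allylic position.

**21 to 19 and 20 (key cut).** Cutting C7–CH2(prenyl) and C8–C1 opens the carbocycle to the monocyclic furan-2,4-dione 19 and dimethylallyl diphosphate 20. This removes the ring, both new skeletal bonds and three stereocentres at once, and leaves C6 allylic, so the arm can be attached by allylic alkylation. The forward step asks an active site to prenylate C7 of one alkene among four, to deliver C1 anti across the E-alkene, and to suppress capture of the C8 cation by the neighbouring prenyl group.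

**19 to 17 to 15 and 16.** The β-diketone is traced to the ynone 17 (hydration), and 17 to the terminal alkyne 15 and isobutyryl chloride 16. Carrying C2/C1 as an ethynyl group avoids an acidic, electrophilic acyl group during ring construction. It also gives the O-bearing carbon one slim and one bulky substituent, which the next cut needs.

**15 to 14 and 3.** The bond between C6 and the carbon between the two carbonyls (C5) is cut to the tetronic acid 14 and the allylic acetate 3. The alternative order, quaternising C5 first and acylating C3 last, would have to tell a prenyl from a geranyl-type chain and cannot be selective. Here the incoming π-allyl must choose between a prenyl-shielded face and an ethynyl-bearing face.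

**14 to 12 to 9 and 10.** Lacey–Dieckmann disconnection of the tetronic acid gives the O-acyl ester 12, then the tertiary propargylic α-hydroxy ester 9 and 5-methylhex-4-enoic acid 10. The C3 stereocentre is now a single carbinol carbon that survives all later steps unchanged.

**9 to 7 and 8; 7 to 6 to 4 and 5.** The carbinol is made by enantioselective alkynylation of keto ester 7 with ethynyltrimethylsilane 8. Keto ester 7 comes from prenyl bromide 5 and the glyoxylate acyl-anion equivalent 4 through dithiane 6, because prenyl organometallics would add through their tertiary terminus.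

**3 to 1.** The arm is one ene reaction and reduction away from geranyl acetate 1, through hydroperoxide 2.

## Roads not taken

**Alternative 1:** The cut is C4–C5. Thiolactone A1, a nine-membered ring with sulfur between C4 and C5, is deprotonated at C5. The carbanion adds to the thioester carbonyl, and triphenylphosphine removes sulfur from the episulfide to give the eight-membered β-keto ester A2. Its merit is that the medium ring is closed first as a heteroatom acylation and the hindered C–C bond then forms intramolecularly by established chemistry. Against it, A2 still lacks the C5 prenyl group, the lactone bridge and the C1 isobutyryl group. C5 has no fixed configuration, the tertiary C3 oxygen must be unmasked and lactonised in the presence of acid-sensitive groups, and the C7/C8 pair must be built separately in an open chain. On certainty this road is better, since every step is known chemistry. The chosen plan sets against it a single step that makes two bonds and three stereocentres, and a far shorter sequence.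

**Alternative 2:** The cut is C5–C9. In carbonate A3, the C4=C5 enolate of a fully substituted eight-membered ring attacks the phenyl carbonate on the C3 oxygen and closes the lactone to A4. The five-membered acyl transfer is favourable, and the C5 centre is necessarily cis to C3 because the tether delivers the acyl group. That is better stereocontrol at C5 than the facial selectivity relied on in step 7 here. The weak points are that the real problem, a cyclooctane bearing C1, C3, C7 and C8 in the right configuration, is pushed upstream without a solution. The C1 methine is also far more acidic than C5–H, and the enolate can be acylated on oxygen. The chosen plan has to set against this its dependence on an enzyme, but it builds the ring and the C7/C8 pair together instead of needing them beforehand.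

**Alternative 3:** The cut is C2–C3. In A5, the enolate at the O-bearing carbon of a furan-2,4-dione attacks a pentafluorophenyl ester at the end of the C6–C1 chain and gives the keto-lactone A6, which is then acylated at C1. It shares the tetronate chemistry used here, the bridge can only form cis, and the closure is a known reaction class. In stereocontrol at C3/C5 and in precedent it is the stronger road. Against it, the chain must carry the C7/C8 pair already and must be joined to the quaternary C5 through a β-branched sp3 carbon, where Tsuji–Trost chemistry is not available. The active ester also has acidic α-hydrogens, and the isobutyryl group must be added afterwards at a hindered carbon. The chosen plan is shorter and more convergent, and has to answer for its key step with a fallback in known chemistry.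

Key step: step 10

## Route

Remark: 4, 10 and 20 (as its ammonium salt) are taken as catalogue compounds, and the 1R configuration of the target is taken to be the thermodynamically preferred one of the epimerisable β-diketone methine.

Step 1
Reactants: 1 geranyl acetate
Product: 3 (2E,5E)-7-hydroxy-3,7-dimethylocta-2,5-dien-1-yl acetate, via tertiary allylic hydroperoxide 2 (not isolated)
Conditions: O2, tetraphenylporphyrin (cat.), visible light, CH2Cl2, 0 °C; then PPh3, 0 °C → rt; chromatography
Reagents that add atoms: dioxygen, O=O
Why: Schenck ene reaction of singlet oxygen at the electron-rich 6,7-alkene (the 2,3-alkene is deactivated by the allylic acetate) shifts the double bond to C5=C6 with E geometry and PPh3 reduces the hydroperoxide; the secondary ene regioisomer that forms alongside is removed by chromatography.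

Step 2
Reactants: 4 ethyl 1,3-dithiane-2-carboxylate; 5 prenyl bromide
Product: 6 ethyl 2-(3-methylbut-2-en-1-yl)-1,3-dithiane-2-carboxylate
Conditions: NaH, DMF–toluene, 0 °C → rt
Reagents that add atoms: none
Why: SN2 alkylation of the stabilised dithiane ester anion (a glyoxylate acyl-anion equivalent) at the primary allylic carbon keeps the prenyl group unrearranged.

Step 3
Reactants: 6 ethyl 2-(3-methylbut-2-en-1-yl)-1,3-dithiane-2-carboxylate
Product: 7 ethyl 5-methyl-2-oxohex-4-enoate
Conditions: MeI, CaCO3, MeCN–H2O (4:1), 45 °C
Reagents that add atoms: water, O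
Why: Alkylative hydrolysis of the dithiane unmasks the ketone without an oxidant or halonium source that would attack the trisubstituted alkene, and the buffered medium limits migration of the β,γ-double bond into conjugation.

Step 4
Reactants: 7 ethyl 5-methyl-2-oxohex-4-enoate; 8 ethynyltrimethylsilane
Product: 9 ethyl (2S)-2-hydroxy-5-methyl-2-[(trimethylsilyl)ethynyl]hex-4-enoate
Conditions: Zn(OTf)2 (20 mol %), threo-3-(tert-butyldimethylsilyloxy)-2-(dimethylamino)-1-(4-nitrophenyl)propan-1-ol (22 mol %), Et3N (30 mol %), toluene, 50 °C
Reagents that add atoms: none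
Why: Catalytic enantioselective addition of a zinc acetylide formed in situ to the chelated α-keto ester, with the face set by the amino alcohol ligand; the ligand antipode is chosen so that the (S)-carbinol, the future C3, is formed.

Step 5
Reactants: 9 ethyl (2S)-2-hydroxy-5-methyl-2-[(trimethylsilyl)ethynyl]hex-4-enoate; 10 5-methylhex-4-enoic acid
Product: 12 ethyl (2S)-5-methyl-2-[(5-methylhex-4-enoyl)oxy]-2-[(trimethylsilyl)ethynyl]hex-4-enoate, via 5-methylhex-4-enoyl chloride 11 (not isolated)
Conditions: 10, (COCl)2, DMF (cat.), CH2Cl2, 0 °C → rt; then 9, pyridine, DMAP (cat.), CH2Cl2, 40 °C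
Reagents that add atoms: none
Why: DMAP-catalysed O-acylation of the tertiary α-hydroxy ester by the acid chloride is the first half of a Lacey–Dieckmann tetronic acid synthesis and does not touch the quaternary centre.

Step 6
Reactants: 12 ethyl (2S)-5-methyl-2-[(5-methylhex-4-enoyl)oxy]-2-[(trimethylsilyl)ethynyl]hex-4-enoate
Product: 14 (5S)-5-ethynyl-4-hydroxy-3,5-bis(3-methylbut-2-en-1-yl)furan-2(5H)-one, via C-silylated tetronic acid 13 (not isolated)
Conditions: LiN(SiMe3)2 (2.5 equiv), THF, −78 → 0 °C; then MeOH, K2CO3, rt; aq. HCl
Reagents that add atoms: none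
Why: Lacey–Dieckmann cyclisation in which the only enolisable position, the CH2 of the acyl group, attacks the neighbouring ethyl ester; the resulting tetronate anion is inert to the methanolic carbonate that then removes the C-silyl group, and the quaternary C5 of the furanone keeps its configuration.

Step 7
Reactants: 14 (5S)-5-ethynyl-4-hydroxy-3,5-bis(3-methylbut-2-en-1-yl)furan-2(5H)-one; 3 (2E,5E)-7-hydroxy-3,7-dimethylocta-2,5-dien-1-yl acetate
Product: 15 (3R,5S)-5-ethynyl-3-[(2E,5E)-7-hydroxy-3,7-dimethylocta-2,5-dien-1-yl]-3,5-bis(3-methylbut-2-en-1-yl)furan-2,4(3H,5H)-dione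
Conditions: Pd(PPh3)4 (5 mol %), Et3N (1.1 equiv), THF, 0 °C → rt
Reagents that add atoms: none
Why: Tsuji–Trost C-allylation of the soft tetronate at the unsubstituted terminus of the π-allyl complex from the primary allylic acetate (O-allyl products re-ionise and funnel to carbon, and the tertiary alcohol is not ionised); the electrophile should enter anti to the prenyl group on the O-bearing carbon, that is syn to the slim ethynyl rod, which sets 3R and places the octadienyl arm cis to the future acyl arm.

Step 8
Reactants: 15 (3R,5S)-5-ethynyl-3-[(2E,5E)-7-hydroxy-3,7-dimethylocta-2,5-dien-1-yl]-3,5-bis(3-methylbut-2-en-1-yl)furan-2,4(3H,5H)-dione; 16 isobutyryl chloride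
Product: 17 (3R,5S)-3-[(2E,5E)-7-hydroxy-3,7-dimethylocta-2,5-dien-1-yl]-3,5-bis(3-methylbut-2-en-1-yl)-5-(4-methyl-3-oxopent-1-yn-1-yl)furan-2,4(3H,5H)-dione
Conditions: PdCl2(PPh3)2 (2 mol %), CuI (4 mol %), Et3N (1.3 equiv), THF, rt
Reagents that add atoms: none
Why: Acyl Sonogashira coupling of a terminal alkyne with an acid chloride gives the ynone at room temperature; the hindered tertiary alcohol is not acylated without an acyl-transfer catalyst and the furandione has no enolisable hydrogen.

Step 9
Reactants: 17 (3R,5S)-3-[(2E,5E)-7-hydroxy-3,7-dimethylocta-2,5-dien-1-yl]-3,5-bis(3-methylbut-2-en-1-yl)-5-(4-methyl-3-oxopent-1-yn-1-yl)furan-2,4(3H,5H)-dione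
Product: 19 (3R,5S)-3-[(2E,5E)-7-hydroxy-3,7-dimethylocta-2,5-dien-1-yl]-3,5-bis(3-methylbut-2-en-1-yl)-5-(4-methyl-3-oxopentanoyl)furan-2,4(3H,5H)-dione, via β-diethylamino enone 18 (not isolated)
Conditions: Et2NH (1.1 equiv), THF, 0 °C; then 10% aq. oxalic acid, THF, rt
Reagents that add atoms: water, O
Why: Conjugate addition of the amine to the ynone places nitrogen on the alkyne carbon attached to the ring, and mild acid hydrolysis of the vinylogous amide releases the 1,3-diketone with the new carbonyl at C2; this two-stage ynone hydration avoids metal or strong-acid activation that the prenyl groups and the tertiary allylic alcohol would not tolerate.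

Step 10
Reactants: 19 (3R,5S)-3-[(2E,5E)-7-hydroxy-3,7-dimethylocta-2,5-dien-1-yl]-3,5-bis(3-methylbut-2-en-1-yl)-5-(4-methyl-3-oxopentanoyl)furan-2,4(3H,5H)-dione; 20 dimethylallyl diphosphate
Product: 21 (1R,3S,4R,5R,7S)-4-[(2E)-4-hydroxy-4-methylpent-2-en-1-yl]-4-methyl-1,3,7-tris(3-methylbut-2-en-1-yl)-5-(2-methylpropanoyl)-8-oxabicyclo[5.2.1]decane-6,9,10-trione (1R,3S,5R,7S,8R in the carbocycle numbering)
Conditions: engineered prenyltransferase (microsomal or purified), MgCl2 (5 mM), HEPES buffer pH 7.5, 5% DMSO, 30 °C
Reagents that add atoms: none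
Why: Proposed new method: the enzyme ionises 20 to the dimethylallyl cation, which adds to C7 of the E-configured C7=C8 alkene of 19, and the tertiary C8 cation is captured on the opposite alkene face by the enol carbon C1 of the β-diketone, the enol proton being lost to give 21. The closest known reaction type is the prenyltransferase-triggered cation–olefin bicyclisation that builds the bicyclo[3.3.1]nonane core of hyperforin-type acylphloroglucinols, which makes the same C7–prenyl and C8–C1 bonds on an intact six-membered trione. Here that ring is already cut to the lactone, so the single ring closed is the eight-membered carbocycle, formed in an 8-endo-trig mode with respect to the alkene. C7 (S) is set by the alkene face that the active site presents to the cation, and C8 (R) follows from anti addition across the E-alkene. C1 (R) is an epimerisable methine expected to settle to its more stable configuration. The step needs prenylation of one alkene among four, carbon and not oxygen capture by the β-diketone, and exclusion of the prenyl group on C5, which could trap the C8 cation in a six-membered ring. The substrate supplies the cis relationship of the two arms (fixed in steps 4 and 7), the E geometry inherited from 1 and a nucleophile held five atoms from C8; the rest has to come from the fold of the active site, which is why enzyme discovery or engineering is part of this step.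

Step 11
Reactants: 21 the bicyclic tertiary allylic alcohol
Product: 22 (1R,3S,4R,5R,7S)-4-[(2E)-4-hydroperoxy-4-methylpent-2-en-1-yl]-4-methyl-1,3,7-tris(3-methylbut-2-en-1-yl)-5-(2-methylpropanoyl)-8-oxabicyclo[5.2.1]decane-6,9,10-trione
Conditions: H2O2 (50% aq., 20 equiv), H2SO4 (cat.), THF, 0 °C
Reagents that add atoms: hydrogen peroxide, OO
Why: Acid-catalysed perhydrolysis (SN1 exchange) of the tertiary allylic alcohol, in which the allyl cation is captured by the large excess of H2O2 at its tertiary terminus so that the E-disubstituted alkene is kept; the isolated prenyl groups are not protonated by catalytic acid at 0 °C and all stereocentres are remote from the reacting carbon.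

## Compound list

1 | geranyl acetate | CC(C)=CCC/C(C)=C/COC(C)=O | starting material
2 | (2E,5E)-7-hydroperoxy-3,7-dimethylocta-2,5-dien-1-yl acetate | CC(C)(OO)/C=C/C/C(C)=C/COC(C)=O | intermediate
3 | (2E,5E)-7-hydroxy-3,7-dimethylocta-2,5-dien-1-yl acetate | CC(C)(O)/C=C/C/C(C)=C/COC(C)=O | intermediate
4 | ethyl 1,3-dithiane-2-carboxylate | CCOC(=O)C1SCCCS1 | starting material
5 | prenyl bromide | CC(C)=CCBr | starting material
6 | ethyl 2-(3-methylbut-2-en-1-yl)-1,3-dithiane-2-carboxylate | CCOC(=O)C1(CC=C(C)C)SCCCS1 | intermediate
7 | ethyl 5-methyl-2-oxohex-4-enoate | CCOC(=O)C(=O)CC=C(C)C | intermediate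
8 | ethynyltrimethylsilane | C#C[Si](C)(C)C | starting material
9 | ethyl (2S)-2-hydroxy-5-methyl-2-[(trimethylsilyl)ethynyl]hex-4-enoate | O[C@@](CC=C(C)C)(C#C[Si](C)(C)C)C(=O)OCC | intermediate
10 | 5-methylhex-4-enoic acid | CC(C)=CCCC(=O)O | starting material
11 | 5-methylhex-4-enoyl chloride | CC(C)=CCCC(Cl)=O | intermediate
12 | ethyl (2S)-5-methyl-2-[(5-methylhex-4-enoyl)oxy]-2-[(trimethylsilyl)ethynyl]hex-4-enoate | CC(C)=CCCC(=O)O[C@@](CC=C(C)C)(C#C[Si](C)(C)C)C(=O)OCC | intermediate
13 | (5S)-4-hydroxy-3,5-bis(3-methylbut-2-en-1-yl)-5-[(trimethylsilyl)ethynyl]furan-2(5H)-one | O1[C@@](CC=C(C)C)(C#C[Si](C)(C)C)C(O)=C(CC=C(C)C)C1=O | intermediate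
14 | (5S)-5-ethynyl-4-hydroxy-3,5-bis(3-methylbut-2-en-1-yl)furan-2(5H)-one | O1[C@@](CC=C(C)C)(C#C)C(O)=C(CC=C(C)C)C1=O | intermediate
15 | (3R,5S)-5-ethynyl-3-[(2E,5E)-7-hydroxy-3,7-dimethylocta-2,5-dien-1-yl]-3,5-bis(3-methylbut-2-en-1-yl)furan-2,4(3H,5H)-dione | CC(C)(O)/C=C/C/C(C)=C/C[C@@]1(CC=C(C)C)C(=O)O[C@@](CC=C(C)C)(C#C)C1=O | intermediate
16 | isobutyryl chloride | CC(C)C(Cl)=O | starting material
17 | (3R,5S)-3-[(2E,5E)-7-hydroxy-3,7-dimethylocta-2,5-dien-1-yl]-3,5-bis(3-methylbut-2-en-1-yl)-5-(4-methyl-3-oxopent-1-yn-1-yl)furan-2,4(3H,5H)-dione | CC(C)(O)/C=C/C/C(C)=C/C[C@@]1(CC=C(C)C)C(=O)O[C@@](CC=C(C)C)(C#CC(=O)C(C)C)C1=O | intermediate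
18 | (3R,5S)-5-[1-(diethylamino)-4-methyl-3-oxopent-1-en-1-yl]-3-[(2E,5E)-7-hydroxy-3,7-dimethylocta-2,5-dien-1-yl]-3,5-bis(3-methylbut-2-en-1-yl)furan-2,4(3H,5H)-dione | CC(C)(O)/C=C/C/C(C)=C/C[C@@]1(CC=C(C)C)C(=O)O[C@@](CC=C(C)C)(C(=CC(=O)C(C)C)N(CC)CC)C1=O | intermediate
19 | (3R,5S)-3-[(2E,5E)-7-hydroxy-3,7-dimethylocta-2,5-dien-1-yl]-3,5-bis(3-methylbut-2-en-1-yl)-5-(4-methyl-3-oxopentanoyl)furan-2,4(3H,5H)-dione | CC(C)(O)/C=C/C/C(C)=C/C[C@@]1(CC=C(C)C)C(=O)O[C@@](CC=C(C)C)(C(=O)CC(=O)C(C)C)C1=O | intermediate
20 | dimethylallyl diphosphate | CC(C)=CCOP(=O)(O)OP(=O)(O)O | starting material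
21 | (1R,3S,4R,5R,7S)-4-[(2E)-4-hydroxy-4-methylpent-2-en-1-yl]-4-methyl-1,3,7-tris(3-methylbut-2-en-1-yl)-5-(2-methylpropanoyl)-8-oxabicyclo[5.2.1]decane-6,9,10-trione | CC(C)=CC[C@H]1C[C@@]2(CC=C(C)C)C(=O)O[C@@](CC=C(C)C)(C(=O)[C@@H](C(=O)C(C)C)[C@]1(C)C/C=C/C(C)(C)O)C2=O | intermediate
22 | (1R,3S,4R,5R,7S)-4-[(2E)-4-hydroperoxy-4-methylpent-2-en-1-yl]-4-methyl-1,3,7-tris(3-methylbut-2-en-1-yl)-5-(2-methylpropanoyl)-8-oxabicyclo[5.2.1]decane-6,9,10-trione | CC(C)=CC[C@H]1C[C@@]2(CC=C(C)C)C(=O)O[C@@](CC=C(C)C)(C(=O)[C@@H](C(=O)C(C)C)[C@]1(C)C/C=C/C(C)(C)OO)C2=O | target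

## Step count and risks

Total: 11 steps. Longest linear sequence: 10 steps (steps 2 to 11); step 1 is a one-step branch.

**Step 10 (the proposed new method).** No enzyme is known to accept 19, so the reaction may not occur at all. If it does, the cation may be transferred to a spectator prenyl group or directly to the β-diketone (carbon or oxygen prenylation without cyclisation). The C8 cation may also be lost by elimination, or be trapped by the prenyl group on C5 in a six-membered ring, because the eight-membered closure is entropically the least favoured of the available paths.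

Fallback in known chemistry, setting out from 14 and returning at 21, in which the two key bonds are made one after the other by polar reactions:
- Tetronic acid 14 is added (Et3N, cat.) in Michael fashion to 6-methyl-3-methylidenehept-5-en-2-one F1, made from commercial 6-methylhept-5-en-2-one by α-methylenation with paraformaldehyde and N-methylanilinium trifluoroacetate. This gives the methyl ketone F2 with the same facial preference as step 7; the ketone α-carbon (C7) stays epimerisable.
- Acyl Sonogashira coupling with 16 gives ynone F3. Diethylamine addition, through enaminone F4, and aqueous oxalic acid give the triketone F5.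
- Intramolecular Knoevenagel condensation (TiCl4, pyridine) of the β-diketone carbon with the methyl ketone closes the eight-membered ring as the alkylidene diketone F6, in which C7 can equilibrate.
- Hosomi–Sakurai conjugate allylation (allyltrimethylsilane, TiCl4, −78 °C) anti to the C7 prenyl group creates the C8 quaternary centre in F7.
- Cross-metathesis with 2-methylbut-3-en-2-ol (second-generation Grubbs catalyst) completes the side chain and delivers 21.

**Step 7.** The facial preference at the tetronate carbon rests only on the size difference between an ethynyl and a prenyl group. It may be small, or reversed if the π-allyl cation avoids the alkyne. The π-allyl intermediate can also lose E geometry by π–σ–π isomerisation, and zerovalent palladium can insert into the propargylic C–O bond.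

Fallback, from 9 to 15, inverting the order so that prenyl enters last:
- 9 is O-acetylated to F8.
- LiN(SiMe3)2 and then K2CO3/MeOH give, through the C-silylated tetronic acid F9, the 3-unsubstituted tetronic acid F10.
- Pd(PPh3)4-catalysed mono-allylation with 3 gives F11.
- A second allylation with 3-methylbut-2-enyl acetate gives 15.

Since 15 and its epimer are diastereomers, they can in either order be separated by chromatography.

**Step 11.** The allyl cation can be captured at its secondary terminus (allylic transposition). Acid can also set off cyclisation of a prenyl group onto the β-diketone enol, and H2O2 can add to the ketones.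

Fallback, from 21 to 22, by radical instead of ionic C–O bond formation:
- Dehydration with the Burgess reagent gives the 1,3-diene F12.
- Mukaiyama–Isayama peroxidation (Co(acac)2, O2, Et3SiH) of the conjugated terminal alkene gives the triethylsilyl peroxide F13.
- HF·pyridine gives 22.

**Step 4.** Enantioselectivity may erode with an aliphatic, enolisable keto ester, and the amine base may move the β,γ-double bond into conjugation before addition.

Fallback, from 7 to 9: lithium (trimethylsilyl)acetylide (from 8 and n-BuLi, THF, −78 °C) gives the racemic carbinol F14, which is resolved by preparative chromatography on a chiral stationary phase.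

## Further compounds

F1 | step 10 | 6-methyl-3-methylidenehept-5-en-2-one | CC(=O)C(=C)CC=C(C)C
F2 | step 10 | (3R,5S)-3-(2-acetyl-5-methylhex-4-en-1-yl)-5-ethynyl-3,5-bis(3-methylbut-2-en-1-yl)furan-2,4(3H,5H)-dione, both epimers at the acetyl-bearing carbon | CC(=O)C(CC=C(C)C)C[C@@]1(CC=C(C)C)C(=O)O[C@@](CC=C(C)C)(C#C)C1=O
F3 | step 10 | (3R,5S)-3-(2-acetyl-5-methylhex-4-en-1-yl)-3,5-bis(3-methylbut-2-en-1-yl)-5-(4-methyl-3-oxopent-1-yn-1-yl)furan-2,4(3H,5H)-dione | CC(=O)C(CC=C(C)C)C[C@@]1(CC=C(C)C)C(=O)O[C@@](CC=C(C)C)(C#CC(=O)C(C)C)C1=O
F4 | step 10 | (3R,5S)-3-(2-acetyl-5-methylhex-4-en-1-yl)-5-[1-(diethylamino)-4-methyl-3-oxopent-1-en-1-yl]-3,5-bis(3-methylbut-2-en-1-yl)furan-2,4(3H,5H)-dione | CC(=O)C(CC=C(C)C)C[C@@]1(CC=C(C)C)C(=O)O[C@@](CC=C(C)C)(C(=CC(=O)C(C)C)N(CC)CC)C1=O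
F5 | step 10 | (3R,5S)-3-(2-acetyl-5-methylhex-4-en-1-yl)-3,5-bis(3-methylbut-2-en-1-yl)-5-(4-methyl-3-oxopentanoyl)furan-2,4(3H,5H)-dione | CC(=O)C(CC=C(C)C)C[C@@]1(CC=C(C)C)C(=O)O[C@@](CC=C(C)C)(C(=O)CC(=O)C(C)C)C1=O
F6 | step 10 | (1R,3S,7S)-4-methyl-1,3,7-tris(3-methylbut-2-en-1-yl)-5-(2-methylpropanoyl)-8-oxabicyclo[5.2.1]dec-4-ene-6,9,10-trione | CC(C)=CC[C@H]1C[C@@]2(CC=C(C)C)C(=O)O[C@@](CC=C(C)C)(C(=O)/C(C(=O)C(C)C)=C1/C)C2=O
F7 | step 10 | (1R,3S,4R,5R,7S)-4-methyl-1,3,7-tris(3-methylbut-2-en-1-yl)-5-(2-methylpropanoyl)-4-(prop-2-en-1-yl)-8-oxabicyclo[5.2.1]decane-6,9,10-trione | CC(C)=CC[C@H]1C[C@@]2(CC=C(C)C)C(=O)O[C@@](CC=C(C)C)(C(=O)[C@@H](C(=O)C(C)C)[C@]1(C)CC=C)C2=O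
F8 | step 7 | ethyl (2S)-2-acetoxy-5-methyl-2-[(trimethylsilyl)ethynyl]hex-4-enoate | CC(=O)O[C@@](CC=C(C)C)(C#C[Si](C)(C)C)C(=O)OCC
F9 | step 7 | (5S)-4-hydroxy-5-(3-methylbut-2-en-1-yl)-5-[(trimethylsilyl)ethynyl]furan-2(5H)-one | O1[C@@](CC=C(C)C)(C#C[Si](C)(C)C)C(O)=CC1=O
F10 | step 7 | (5S)-5-ethynyl-4-hydroxy-5-(3-methylbut-2-en-1-yl)furan-2(5H)-one | O1[C@@](CC=C(C)C)(C#C)C(O)=CC1=O
F11 | step 7 | (5S)-5-ethynyl-4-hydroxy-3-[(2E,5E)-7-hydroxy-3,7-dimethylocta-2,5-dien-1-yl]-5-(3-methylbut-2-en-1-yl)furan-2(5H)-one | O1[C@@](CC=C(C)C)(C#C)C(O)=C(C/C=C(C)/C/C=C/C(C)(C)O)C1=O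
F12 | step 11 | (1R,3S,4R,5R,7S)-4-methyl-4-[(2E)-4-methylpenta-2,4-dien-1-yl]-1,3,7-tris(3-methylbut-2-en-1-yl)-5-(2-methylpropanoyl)-8-oxabicyclo[5.2.1]decane-6,9,10-trione | CC(C)=CC[C@H]1C[C@@]2(CC=C(C)C)C(=O)O[C@@](CC=C(C)C)(C(=O)[C@@H](C(=O)C(C)C)[C@]1(C)C/C=C/C(C)=C)C2=O
F13 | step 11 | triethylsilyl peroxide of 22 | CC(C)=CC[C@H]1C[C@@]2(CC=C(C)C)C(=O)O[C@@](CC=C(C)C)(C(=O)[C@@H](C(=O)C(C)C)[C@]1(C)C/C=C/C(C)(C)OO[Si](CC)(CC)CC)C2=O
F14 | step 4 | racemic ethyl 2-hydroxy-5-methyl-2-[(trimethylsilyl)ethynyl]hex-4-enoate | CCOC(=O)C(O)(CC=C(C)C)C#C[Si](C)(C)C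
A1 | alternative 1 | nine-membered thiolactone with sulfur between C4 and C5 | CC(C)=CC[C@H]1CC(C(=O)OC)SC(=O)[C@@](CC=C(C)C)(OCOC)C(=O)C[C@]1(C)C/C=C/C(C)(C)O[Si](CC)(CC)CC
A2 | alternative 1 | eight-membered β-keto ester with C5–H | CC(C)=CC[C@H]1CC(C(=O)OC)C(=O)[C@@](CC=C(C)C)(OCOC)C(=O)C[C@]1(C)C/C=C/C(C)(C)O[Si](CC)(CC)CC
A3 | alternative 2 | eight-membered triketone with phenyl carbonate on the C3 oxygen | CC(C)=CC[C@H]1CC(CC=C(C)C)C(=O)[C@@](CC=C(C)C)(OC(=O)Oc2ccccc2)C(=O)[C@@H](C(=O)C(C)C)[C@]1(C)C/C=C/C(C)(C)O[Si](CC)(CC)CC
A4 | alternative 2 | triethylsilyl ether of 21 | CC(C)=CC[C@H]1C[C@@]2(CC=C(C)C)C(=O)O[C@@](CC=C(C)C)(C(=O)[C@@H](C(=O)C(C)C)[C@]1(C)C/C=C/C(C)(C)O[Si](CC)(CC)CC)C2=O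
A5 | alternative 3 | furan-2,4-dione with C3–H and a pentafluorophenyl ester at the end of the C6–C1 chain | CC(C)=CC[C@@H](C[C@@]1(CC=C(C)C)C(=O)OC(CC=C(C)C)C1=O)[C@](C)(CC(=O)Oc1c(F)c(F)c(F)c(F)c1F)C/C=C/C(C)(C)O[Si](CC)(CC)CC
A6 | alternative 3 | bicyclic keto-lactone lacking the C1 isobutyryl group, triethylsilyl ether | CC(C)=CC[C@H]1C[C@@]2(CC=C(C)C)C(=O)O[C@@](CC=C(C)C)(C(=O)C[C@]1(C)C/C=C/C(C)(C)O[Si](CC)(CC)CC)C2=O
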